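**Retrosynthetic overview**

1. The oxirane is made last by Sharpless epoxidation of a 13E allylic alcohol; its C13–C16 end is grown from a C9 allyl group (hydroboration, Ohira–Bestmann alkynylation, Negishi carboalumination/CH2O).
2. The C4 quaternary centre comes from α-face C-methylation of a ring A ester enolate; a surplus C2=C3 bond is removed with diimide.
3. Ring A is closed by a [3+3] annulation of a ring B 2-alkylidene ketone (O=C10–C5=C4H–CO2Me) with allylidenetriphenylphosphorane (C1–C3): Michael addition makes C3–C4 and an intramolecular Wittig reaction makes C1=C10 in the same flask.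
4. Enabling feature: in ring A the sp2 ring-fusion carbon C10 and the ester-bearing C4 both flank C5, so C10, C5 and C4 are the carbonyl, α- and β-carbons of an exocyclic enone on ring B; the quaternary C9 leaves C5 as the only enolisable position and C1=C10 as the only possible olefin.
5. Ring B is bought as 2-methylcyclohex-2-enone; C8 and C9 are set by copper-catalysed asymmetric methyl addition and enolate allylation. Ring order: B, then A, then the oxirane.

Key step: step 3

Remark: the discussion uses halimane numbering (ring A = C1–C5 and C10, ring B = C5–C10, ester carbon C18 and methyl C19 on C4, methyls on C8 and C9, side chain C11–C16 on C9; α is the face of the C8 and C9 methyl groups), whereas compound names use systematic locants; methyl glyoxylate is assumed to be used as the free aldehyde, liberated from its commercial methyl hemiacetal just before use.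

**Route**

Step 1
Reactants: 1 2-methylcyclohex-2-en-1-one
Product: 4 (2S,3R)-2,3-dimethyl-2-(prop-2-en-1-yl)cyclohexan-1-one, via dimethylaluminium enolate 2 (not isolated), via lithium aluminate enolate 3 (not isolated)
Conditions: Me3Al (1.4 equiv), Cu(O2CC4H3S) (copper thiophene-2-carboxylate, 2 mol %), chiral BINOL-derived phosphoramidite ligand (4 mol %, the antipode that gives 3R), Et2O, −30 °C; then MeLi (1.1 equiv), THF, −30 °C; allyl iodide (2 equiv), −30 → 0 °C; aq. NH4Cl
Reagents that add atoms: trimethylaluminium, C[Al](C)C; allyl iodide, C=CCI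
Why: Copper-catalysed asymmetric conjugate addition of Me3Al sets C8 under catalyst control, and the regiodefined enolate, activated as its lithium aluminate, should be C-allylated anti to the adjacent C8 methyl, giving the cis 8,9-dimethyl array with the allyl group on the β face (conjugate addition–enolate alkylation).

Step 2
Reactants: 4 (2S,3R)-2,3-dimethyl-2-(prop-2-en-1-yl)cyclohexan-1-one; 5 methyl glyoxylate
Product: 9 methyl (2E)-[(3S,4R)-3,4-dimethyl-2-oxo-3-(prop-2-en-1-yl)cyclohexylidene]acetate, via lithium enolate 6 (not isolated), via lithium aldolate 7 (not isolated), via aldol mesylate 8 (not isolated)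
Conditions: LiN(iPr)2 (1.1 equiv), THF, −78 °C; 5 (1.3 equiv), −78 °C; MsCl (1.3 equiv), −78 → 0 °C; Et3N (3 equiv), 0 °C → rt
Reagents that add atoms: none
Why: Only C5 of 4 can be enolised (C9 is quaternary), so the lithium enolate should add to the aldehyde of 5 and the mesylated aldolate should eliminate by E1cB to the doubly conjugated E alkylidene (aldol condensation); no stereocentre of the target is made here.

Step 3
Reactants: 9 methyl (2E)-[(3S,4R)-3,4-dimethyl-2-oxo-3-(prop-2-en-1-yl)cyclohexylidene]acetate; 10 allyltriphenylphosphonium bromide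
Product: 14 methyl (5S,6R,8aS)-5,6-dimethyl-5-(prop-2-en-1-yl)-1,5,6,7,8,8a-hexahydronaphthalene-1-carboxylate as both epimers at the ester-bearing carbon, via allylidene ylide 11 (not isolated), via phosphonium enolate zwitterion 12 (not isolated), via keto ylide 13 (not isolated)
Conditions: 10 (1.1 equiv), KOtBu (1.05 equiv), THF, 0 °C; 9 added at −78 °C; → rt, then 50 °C
Reagents that add atoms: none
Why: The γ-carbon of ylide 11 adds in Michael fashion to C4, the unsubstituted β-terminus of the exocyclic enone of 9 (C3–C4 bond, enolate 12), a proton is shuttled from C3 to C5 by the tert-butanol present to give the allylic ylide 13, and the carbon next to phosphorus (C1) then attacks the C10 ketone in an intramolecular Wittig olefination that releases Ph3PO and leaves the C1=C10 and C2=C3 double bonds. The closest known reaction type is the [3+3] annulation of allylidenetriphenylphosphorane with α,β-unsaturated ketones and alkylidene β-keto esters to give cyclohexa-1,3-dienes. Ring A is closed by 6-exo-trig attack of the ylide carbon on the carbonyl group. C5 is created by protonation of the enolate and stays epimerisable beside the ketone until the olefination, which should select the epimer whose ring B chair holds the C8 methyl, the C9 allyl group and the C4 side chain equatorial, since only there can C1 reach C10 along the axial trajectory past hydrogens alone, whereas the other epimer must place the C8 methyl axial and syn to that trajectory (Curtin–Hammett control by C8 and C9, H-5 ending cis to the C9 methyl); C4 is formed without control and is carried on as both epimers because step 4 planarises it. The step needs attack through the ylide γ-carbon at C4 rather than C5 and olefination of the ketone only: C4 is the open CH terminus β to the ketone whereas C5 is fully substituted, adducts formed through the carbon next to phosphorus cannot cyclise and revert, the esters are inert to the semistabilised ylide, and the quaternary C9 both shields the ketone of 9 from direct olefination and rules out enolisation away from C5.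

Step 4
Reactants: 14 methyl (5S,6R,8aS)-5,6-dimethyl-5-(prop-2-en-1-yl)-1,5,6,7,8,8a-hexahydronaphthalene-1-carboxylate
Product: 16 methyl (1S,5S,6R,8aR)-1,5,6-trimethyl-5-(prop-2-en-1-yl)-1,5,6,7,8,8a-hexahydronaphthalene-1-carboxylate, via lithium trienolate 15 (not isolated)
Conditions: LiN(iPr)2 (1.2 equiv), THF, −78 °C; MeI (3 equiv), −78 → −20 °C
Reagents that add atoms: iodomethane, CI
Why: Deprotonation at C4 gives an extended ester enolate that should be alkylated at its α-carbon (kinetic α-alkylation), and MeI should enter from the α face, syn to the small H-5 and anti to the C6 methylene of ring B that shields the β face, which sets the quaternary C4 with its methyl cis to H-5 and the ester on the β face.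

Step 5
Reactants: 16 methyl (1S,5S,6R,8aR)-1,5,6-trimethyl-5-(prop-2-en-1-yl)-1,5,6,7,8,8a-hexahydronaphthalene-1-carboxylate
Product: 18 methyl (1S,5S,6R,8aR)-5-(3-hydroxypropyl)-1,5,6-trimethyl-1,5,6,7,8,8a-hexahydronaphthalene-1-carboxylate, via alkyl-9-BBN adduct 17 (not isolated)
Conditions: 9-BBN (1.2 equiv), THF, 0 °C → rt; then 3 M NaOH, 30% H2O2, 0 °C → rt
Reagents that add atoms: hydrogen peroxide, OO
Why: 9-BBN should hydroborate the monosubstituted allyl alkene far faster than the cis-disubstituted and trisubstituted ring alkenes and place boron on the terminal carbon, and oxidation with retention gives the primary alcohol (hydroboration–oxidation).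

Step 6
Reactants: 18 methyl (1S,5S,6R,8aR)-5-(3-hydroxypropyl)-1,5,6-trimethyl-1,5,6,7,8,8a-hexahydronaphthalene-1-carboxylate
Product: 19 methyl (1S,5S,6R,8aR)-5-(3-hydroxypropyl)-1,5,6-trimethyl-1,2,3,5,6,7,8,8a-octahydronaphthalene-1-carboxylate
Conditions: KO2CN=NCO2K (8 equiv), AcOH (16 equiv, slow addition), MeOH/pyridine, rt
Reagents that add atoms: none
Why: Diimide delivers H2 by a concerted syn 1,2-addition and discriminates strongly by substitution, so the cis-disubstituted C2=C3 bond should be reduced while the trisubstituted C1=C10 bond beside the quaternary C9 stays, with no 1,4-addition or double-bond shift (diimide reduction).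

Step 7
Reactants: 19 methyl (1S,5S,6R,8aR)-5-(3-hydroxypropyl)-1,5,6-trimethyl-1,2,3,5,6,7,8,8a-octahydronaphthalene-1-carboxylate
Product: 20 methyl (1S,5S,6R,8aR)-1,5,6-trimethyl-5-(3-oxopropyl)-1,2,3,5,6,7,8,8a-octahydronaphthalene-1-carboxylate
Conditions: PhI(OAc)2 (1.1 equiv), TEMPO (10 mol %), CH2Cl2, rt
Reagents that add atoms: none
Why: The oxoammonium-mediated oxidation (TEMPO/PhI(OAc)2) should take the primary alcohol to the aldehyde without touching the trisubstituted alkene or the ester.

Step 8
Reactants: 20 methyl (1S,5S,6R,8aR)-1,5,6-trimethyl-5-(3-oxopropyl)-1,2,3,5,6,7,8,8a-octahydronaphthalene-1-carboxylate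
Product: 21 methyl (1S,5S,6R,8aR)-5-(but-3-yn-1-yl)-1,5,6-trimethyl-1,2,3,5,6,7,8,8a-octahydronaphthalene-1-carboxylate
Conditions: dimethyl (1-diazo-2-oxopropyl)phosphonate (1.3 equiv), K2CO3 (2 equiv), MeOH, 0 °C → rt
Reagents that add atoms: dimethyl (1-diazo-2-oxopropyl)phosphonate, COP(=O)(OC)C(=[N+]=[N-])C(C)=O
Why: Seyferth–Gilbert homologation in the Ohira–Bestmann form should convert the aldehyde into the terminal alkyne with one added carbon under K2CO3/MeOH, where the methyl ester can only exchange with itself and the quaternary C4 cannot epimerise.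

Step 9
Reactants: 21 methyl (1S,5S,6R,8aR)-5-(but-3-yn-1-yl)-1,5,6-trimethyl-1,2,3,5,6,7,8,8a-octahydronaphthalene-1-carboxylate
Product: 24 methyl (1S,5S,6R,8aR)-5-[(3E)-5-hydroxy-3-methylpent-3-en-1-yl]-1,5,6-trimethyl-1,2,3,5,6,7,8,8a-octahydronaphthalene-1-carboxylate, via alkenylalane 22 (not isolated), via lithium alkenylaluminate 23 (not isolated)
Conditions: Me3Al (2.5 equiv), Cp2ZrCl2 (0.25 equiv), CH2Cl2, 0 °C → rt; volatiles removed; n-BuLi (1 equiv), THF/hexane, −78 °C; (CH2O)n (5 equiv), −78 °C → rt; aq. potassium sodium tartrate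
Reagents that add atoms: trimethylaluminium, C[Al](C)C; formaldehyde (from paraformaldehyde), C=O
Why: Zirconium-catalysed syn carboalumination (Negishi) should add CH3 to the internal and aluminium to the terminal alkyne carbon, and the alkenylalane, as its lithium aluminate, should add to formaldehyde with retention, fixing the 13E trisubstituted allylic alcohol, while the neopentyl-type C18 ester is expected to be too hindered to compete at low temperature.

Step 10
Reactants: 24 methyl (1S,5S,6R,8aR)-5-[(3E)-5-hydroxy-3-methylpent-3-en-1-yl]-1,5,6-trimethyl-1,2,3,5,6,7,8,8a-octahydronaphthalene-1-carboxylate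
Product: 25 methyl (1S,5S,6R,8aR)-5-{2-[(2S,3S)-3-(hydroxymethyl)-2-methyloxiran-2-yl]ethyl}-1,5,6-trimethyl-1,2,3,5,6,7,8,8a-octahydronaphthalene-1-carboxylate
Conditions: Ti(OiPr)4 (10 mol %), L-(+)-diethyl tartrate (12 mol %), t-BuOOH (2 equiv, in decane), 4 Å molecular sieves, CH2Cl2, −20 °C
Reagents that add atoms: tert-butyl hydroperoxide, CC(C)(C)OO
Why: Sharpless asymmetric epoxidation is directed by the allylic hydroxyl, so only C13=C14 should react and the isolated C1=C10 alkene is left, and with L-(+)-diethyl tartrate oxygen is delivered to the face of the E allylic alcohol that gives the 13S,14S epoxy alcohol (reagent control), the cis relation of the C13 methyl and C15 following from the alkene geometry.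

**Compound list**

1 | 2-methylcyclohex-2-en-1-one | CC1=CCCCC1=O | starting material
2 | dimethylaluminium (3R)-2,3-dimethylcyclohex-1-en-1-olate | C[Al](C)OC1=C(C)[C@H](C)CCC1 | intermediate
3 | lithium trimethyl[(3R)-2,3-dimethylcyclohex-1-en-1-olato]aluminate | [Li+].C[Al-](C)(C)OC1=C(C)[C@H](C)CCC1 | intermediate
4 | (2S,3R)-2,3-dimethyl-2-(prop-2-en-1-yl)cyclohexan-1-one | O=C1CCC[C@@H](C)[C@]1(C)CC=C | intermediate
5 | methyl glyoxylate (methyl 2-oxoacetate) | COC(=O)C=O | starting material
6 | lithium (5R,6S)-5,6-dimethyl-6-(prop-2-en-1-yl)cyclohex-1-en-1-olate | [Li]OC1=CCC[C@@H](C)[C@]1(C)CC=C | intermediate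
7 | lithium aldolate: methyl 2-[(3S,4R)-3,4-dimethyl-2-oxo-3-(prop-2-en-1-yl)cyclohexyl]-2-(lithiooxy)acetate, mixture at the two new centres | COC(=O)C(O[Li])C1CC[C@@H](C)[C@](C)(CC=C)C1=O | intermediate
8 | methyl 2-[(3S,4R)-3,4-dimethyl-2-oxo-3-(prop-2-en-1-yl)cyclohexyl]-2-(methanesulfonyloxy)acetate, mixture at the two new centres | COC(=O)C(OS(C)(=O)=O)C1CC[C@@H](C)[C@](C)(CC=C)C1=O | intermediate
9 | methyl (2E)-[(3S,4R)-3,4-dimethyl-2-oxo-3-(prop-2-en-1-yl)cyclohexylidene]acetate | COC(=O)/C=C1\CC[C@@H](C)[C@](C)(CC=C)C1=O | intermediate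
10 | allyltriphenylphosphonium bromide | C=CC[P+](c1ccccc1)(c1ccccc1)c1ccccc1.[Br-] | starting material
11 | allylidenetriphenylphosphorane | C=CC=P(c1ccccc1)(c1ccccc1)c1ccccc1 | intermediate
12 | Michael adduct: ring B enolate (O− on C10, C5=C10) carrying on C5 the chain CH(CO2Me)CH2CH=CH–P+Ph3, mixture at C4 | COC(=O)C(CC=C[P+](c1ccccc1)(c1ccccc1)c1ccccc1)C1=C([O-])[C@@](C)(CC=C)[C@H](C)CC1 | intermediate
13 | keto ylide: methyl 2-[(3S,4R)-3,4-dimethyl-2-oxo-3-(prop-2-en-1-yl)cyclohexyl]-5-(triphenyl-λ5-phosphanylidene)pent-3-enoate, mixture at C4 and C5 | COC(=O)C(C=CC=P(c1ccccc1)(c1ccccc1)c1ccccc1)C1CC[C@@H](C)[C@](C)(CC=C)C1=O | intermediate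
14 | methyl (5S,6R,8aS)-5,6-dimethyl-5-(prop-2-en-1-yl)-1,5,6,7,8,8a-hexahydronaphthalene-1-carboxylate, both epimers at the ester-bearing carbon | COC(=O)C1C=CC=C2[C@H]1CC[C@@H](C)[C@]2(C)CC=C | intermediate
15 | lithium trienolate of 14 (O-lithio ketene acetal at C4, conjugated with C2=C3 and C1=C10) | [Li]OC(OC)=C1C=CC=C2[C@H]1CC[C@@H](C)[C@]2(C)CC=C | intermediate
16 | methyl (1S,5S,6R,8aR)-1,5,6-trimethyl-5-(prop-2-en-1-yl)-1,5,6,7,8,8a-hexahydronaphthalene-1-carboxylate | COC(=O)[C@@]1(C)C=CC=C2[C@H]1CC[C@@H](C)[C@]2(C)CC=C | intermediate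
17 | B-alkyl-9-borabicyclo[3.3.1]nonane from 16 (boron on the terminal carbon of the former allyl group) | COC(=O)[C@@]1(C)C=CC=C2[C@H]1CC[C@@H](C)[C@]2(C)CCCB1C2CCCC1CCC2 | intermediate
18 | methyl (1S,5S,6R,8aR)-5-(3-hydroxypropyl)-1,5,6-trimethyl-1,5,6,7,8,8a-hexahydronaphthalene-1-carboxylate | COC(=O)[C@@]1(C)C=CC=C2[C@H]1CC[C@@H](C)[C@]2(C)CCCO | intermediate
19 | methyl (1S,5S,6R,8aR)-5-(3-hydroxypropyl)-1,5,6-trimethyl-1,2,3,5,6,7,8,8a-octahydronaphthalene-1-carboxylate | COC(=O)[C@@]1(C)CCC=C2[C@H]1CC[C@@H](C)[C@]2(C)CCCO | intermediate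
20 | methyl (1S,5S,6R,8aR)-1,5,6-trimethyl-5-(3-oxopropyl)-1,2,3,5,6,7,8,8a-octahydronaphthalene-1-carboxylate | COC(=O)[C@@]1(C)CCC=C2[C@H]1CC[C@@H](C)[C@]2(C)CCC=O | intermediate
21 | methyl (1S,5S,6R,8aR)-5-(but-3-yn-1-yl)-1,5,6-trimethyl-1,2,3,5,6,7,8,8a-octahydronaphthalene-1-carboxylate | COC(=O)[C@@]1(C)CCC=C2[C@H]1CC[C@@H](C)[C@]2(C)CCC#C | intermediate
22 | (E)-alkenyl(dimethyl)alane from 21 (CH3 on C13, AlMe2 on C14) | COC(=O)[C@@]1(C)CCC=C2[C@H]1CC[C@@H](C)[C@]2(C)CC/C(C)=C/[Al](C)C | intermediate
23 | lithium (E)-alkenyl(butyl)dimethylaluminate from 22 | [Li+].COC(=O)[C@@]1(C)CCC=C2[C@H]1CC[C@@H](C)[C@]2(C)CC/C(C)=C/[Al-](C)(C)CCCC | intermediate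
24 | methyl (1S,5S,6R,8aR)-5-[(3E)-5-hydroxy-3-methylpent-3-en-1-yl]-1,5,6-trimethyl-1,2,3,5,6,7,8,8a-octahydronaphthalene-1-carboxylate | COC(=O)[C@@]1(C)CCC=C2[C@H]1CC[C@@H](C)[C@]2(C)CC/C(C)=C/CO | intermediate
25 | methyl (1S,5S,6R,8aR)-5-{2-[(2S,3S)-3-(hydroxymethyl)-2-methyloxiran-2-yl]ethyl}-1,5,6-trimethyl-1,2,3,5,6,7,8,8a-octahydronaphthalene-1-carboxylate | COC(=O)[C@@]1(C)CCC=C2[C@H]1CC[C@@H](C)[C@]2(C)CC[C@]1(C)O[C@H]1CO | target

**Step count and risks**

Total step count: 10. Longest linear sequence: 10 steps (1 → 25).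

Steps most likely to fail:

- Step 3 (key step). What may go wrong:
  - base-mediated drift of the exocyclic double bond of 9 into ring B before the ylide adds;
  - a reversible Michael addition that stalls before the slow olefination of the hindered ketone;
  - incomplete equilibration at C5 before ring closure;
  - deprotonation of the product at C4 by remaining ylide, with migration of the diene into conjugation.

  Fallback (leaves the route at 9, returns at 19): copper-catalysed conjugate addition of commercial 2-(1,3-dioxolan-2-yl)ethylmagnesium bromide (CuBr·SMe2, THF, −78 °C) to C4 of 9 would give the keto acetal F1. Aqueous HCl in THF would free the keto aldehyde F2. An intramolecular McMurry coupling (TiCl3, Zn(Cu), DME, reflux, high dilution) would join C1 to C10 and give the C2–C3-saturated allyl ester F3, with C5 selected as in step 3. LiN(iPr)2/MeI would give the C4-methylated ester F4, and 9-BBN followed by NaOH/H2O2 would deliver 19.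

- Step 4. What may go wrong: alkylation of the delocalised trienolate at C2 or C10 instead of C4, or insufficient facial discrimination at C4.

  Fallback (leaves the route at 14, returns at 19): 9-BBN then NaOH/H2O2 on the allyl group of 14 would give the diene alcohol F5, and diimide the monoene alcohol F6. C-methylation of the dianion of F6 (LiN(iPr)2, 2.2 equiv; MeI, 1.0 equiv, −78 °C) would give 19 directly. This simple ester enolate can only be alkylated at C4 and presents the same α face.

- Step 9. What may go wrong: attack of butyllithium or of the aluminate on the C18 ester during ate formation, or incomplete hydroxymethylation of the alkenylalane.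

  Fallback (leaves the route at 21, returns at 24): the same carboalumination quenched with I2 would give the E vinyl iodide F7. Stille coupling of F7 with (tributylstannyl)methanol (Pd(PPh3)4, toluene, 80 °C) would give 24 without any organolithium.

**Further compounds**

F1 | step 3 | methyl 2-[(3S,4R)-3,4-dimethyl-2-oxo-3-(prop-2-en-1-yl)cyclohexyl]-4-(1,3-dioxolan-2-yl)butanoate, mixture at C4 and C5 | COC(=O)C(CCC1OCCO1)C1CC[C@@H](C)[C@](C)(CC=C)C1=O
F2 | step 3 | methyl 2-[(3S,4R)-3,4-dimethyl-2-oxo-3-(prop-2-en-1-yl)cyclohexyl]-5-oxopentanoate, mixture at C4 and C5 | COC(=O)C(CCC=O)C1CC[C@@H](C)[C@](C)(CC=C)C1=O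
F3 | step 3 | methyl (5S,6R,8aS)-5,6-dimethyl-5-(prop-2-en-1-yl)-1,2,3,5,6,7,8,8a-octahydronaphthalene-1-carboxylate, both epimers at the ester-bearing carbon | COC(=O)C1CCC=C2[C@H]1CC[C@@H](C)[C@]2(C)CC=C
F4 | step 3 | methyl (1S,5S,6R,8aR)-1,5,6-trimethyl-5-(prop-2-en-1-yl)-1,2,3,5,6,7,8,8a-octahydronaphthalene-1-carboxylate | COC(=O)[C@@]1(C)CCC=C2[C@H]1CC[C@@H](C)[C@]2(C)CC=C
F5 | step 4 | methyl (5S,6R,8aS)-5-(3-hydroxypropyl)-5,6-dimethyl-1,5,6,7,8,8a-hexahydronaphthalene-1-carboxylate, both epimers at the ester-bearing carbon | COC(=O)C1C=CC=C2[C@H]1CC[C@@H](C)[C@]2(C)CCCO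
F6 | step 4 | methyl (5S,6R,8aS)-5-(3-hydroxypropyl)-5,6-dimethyl-1,2,3,5,6,7,8,8a-octahydronaphthalene-1-carboxylate, both epimers at the ester-bearing carbon | COC(=O)C1CCC=C2[C@H]1CC[C@@H](C)[C@]2(C)CCCO
F7 | step 9 | methyl (1S,5S,6R,8aR)-5-[(3E)-4-iodo-3-methylbut-3-en-1-yl]-1,5,6-trimethyl-1,2,3,5,6,7,8,8a-octahydronaphthalene-1-carboxylate | COC(=O)[C@@]1(C)CCC=C2[C@H]1CC[C@@H](C)[C@]2(C)CC/C(C)=C/I
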